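**Retrosynthetic overview**

1. The Z-styryl arm on C4 of unit 1 is attached last, by Suzuki coupling of a C4 triflate with a Z-styrylboronate. All methyl ethers are exchanged for silyl ethers before the alkene exists, because acid would close such a stilbene onto the neighbouring oxygenated ring of unit 2.
2. The C3(unit 1)–C4'(unit 2) bond comes from nickel-catalysed decarboxylative arylation of the C3 N-acyloxyphthalimide of unit 1 with the C4' arylzinc of unit 2; the C2 aryl group directs the new bond trans.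
3. The strategy rests on unit 1: its dihydrobenzofuran (O1, C2 with the 4-hydroxyphenyl group, C3, benzo ring C3a–C7a with oxygen on C6 and the arm on C4) is (2S)-naringenin with one carbon taken out of the ring. The C2 aryl group, its configuration and the ring-A oxygens are already in place, and the former 5-oxygen lands on C4 as the handle. The disconnection is the oxidative shift of the ring-A carbon from the carbonyl carbon to C3 of the protected flavanone.
4. Unit 2 has the opposite absolute sense (2R,3R against 2S,3S), so it is made by the same contraction from the (2R)-flavanone, obtained by rhodium-catalysed asymmetric conjugate addition to a chromone. Its C3 carboxylate is then exchanged for the 3,5-dimethoxyphenyl group and its C4 oxygen for bromine.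
5. Ring order: dihydrofuran ring of unit 1 (step 3), dihydrofuran ring of unit 2 (step 9), each by contraction of a pyranone; no ring is formed after the fragment union.

Key step: step 3

Assumptions: (2S)-naringenin is bought as the single enantiomer (purity checked by chiral HPLC and, if needed, raised by crystallising 2). 3,5-Dimethoxyphenylmagnesium chloride (THF solution) and tert-butyl(4-ethynylphenoxy)dimethylsilane are taken as catalogue items.

**Route**

Step 1
Reactants: 1 (2S)-naringenin
Product: 2 (2S)-5-hydroxy-7-methoxy-2-(4-methoxyphenyl)chroman-4-one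
Conditions: TMSCHN2 (4 equiv, in portions), toluene/MeOH 3:2, 0 °C → rt, no added base
Reagents that add atoms: trimethylsilyldiazomethane C[Si](C)(C)C=[N+]=[N-]
Why: Diazoalkane O-methylation should convert the free 7- and 4'-hydroxyls but not the 5-hydroxyl hydrogen-bonded to the C4 carbonyl, and without base neither the chalcone nor the 4'-phenoxide/quinone-methide pathway that racemises C2 is open.

Step 2
Reactants: 2 (2S)-5-hydroxy-7-methoxy-2-(4-methoxyphenyl)chroman-4-one
Product: 3 (2S)-5-(benzyloxy)-7-methoxy-2-(4-methoxyphenyl)chroman-4-one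
Conditions: BnBr (3 equiv), Ag2O (2 equiv), DMF, rt, dark
Reagents that add atoms: benzyl bromide BrCc1ccccc1
Why: Silver-oxide-assisted Williamson etherification (Purdie/Kuhn type) alkylates the chelated phenol through halide abstraction by silver, without a carbonate or alkoxide base that could enolise C3 and open the pyranone by retro-oxa-Michael reaction, so C2 should remain S.

Step 3
Reactants: 3 (2S)-5-(benzyloxy)-7-methoxy-2-(4-methoxyphenyl)chroman-4-one
Product: 6 methyl (2S,3S)-4-(benzyloxy)-6-methoxy-2-(4-methoxyphenyl)-2,3-dihydrobenzofuran-3-carboxylate, via enol ether 4 (not isolated), via C3 iodane ketal 5 (not isolated)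
Conditions: PhI(OAc)2 (1.2 equiv), H2SO4 (0.5 equiv), HC(OMe)3, 0 °C → rt; aq. NaHCO3 work-up
Reagents that add atoms: trimethyl orthoformate COC(OC)OC (ester methoxy group); water O (ester carbonyl oxygen, on hydrolytic work-up)
Why: Under H2SO4 in the orthoformate the C4 ketone is ketalised and loses methanol to enol ether 4; PhI(OAc)2 then attacks C3 from the face opposite the C2 aryl group and methanol returns to C4 (5); the ring-A carbon C4a, antiperiplanar to the equatorial C3–I bond, moves from C4 to C3 as iodobenzene departs, and the dimethoxycarbenium ion left at the old C4 ends as the methyl ester on work-up. This is the established oxidative ring contraction of flavanones to methyl trans-2-aryl-2,3-dihydrobenzofuran-3-carboxylates, a 1,2-aryl shift onto a carbon bearing a trivalent iodine nucleofuge. The dihydrofuran ring (O1–C2–C3–C3a–C7a) is closed by contraction: the arene ipso carbon displaces iodine at C3 through a bridged phenonium-type transition state (formally 3-exo-tet), so C3–C3a forms while C4 leaves the ring. C3 is the new stereocentre; anti iodination followed by invertive migration puts CO2Me trans to the aryl group, which is also the thermodynamic epimer, while C2 takes no part and keeps the S configuration of naringenin. The step needs ring-A migration to win over the shift of the 4-methoxyphenyl group (isoflavone) and over loss of HX (flavone); the ketal holds the aryl group and the C–I bond diequatorial so that only the C4–C4a bond is aligned with the leaving group, and C4a is activated by two ortho oxygens and a para methoxy group. No base is present and the acid is substoichiometric at or below room temperature, so the flavanone should not open to its chalcone.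

Step 4
Reactants: 6 methyl (2S,3S)-4-(benzyloxy)-6-methoxy-2-(4-methoxyphenyl)-2,3-dihydrobenzofuran-3-carboxylate
Product: 7 (2S,3S)-4-(benzyloxy)-6-methoxy-2-(4-methoxyphenyl)-2,3-dihydrobenzofuran-3-carboxylic acid
Conditions: LiOH·H2O, THF/MeOH/H2O, 40 °C; then 1 M HCl
Reagents that add atoms: lithium hydroxide [Li+].[OH-]
Why: Ester saponification (acyl substitution); any C3 enolate reprotonates to the more stable trans acid, and loss of the aryloxide from that enolate is stereoelectronically disfavoured (the reverse of a 5-endo-trig closure), so the ring and C2 should be preserved.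

Step 5
Reactants: 7 (2S,3S)-4-(benzyloxy)-6-methoxy-2-(4-methoxyphenyl)-2,3-dihydrobenzofuran-3-carboxylic acid
Product: 8 1,3-dioxoisoindolin-2-yl (2S,3S)-4-(benzyloxy)-6-methoxy-2-(4-methoxyphenyl)-2,3-dihydrobenzofuran-3-carboxylate
Conditions: N-hydroxyphthalimide, iPrN=C=NiPr, DMAP (cat.), CH2Cl2, rt
Reagents that add atoms: N-hydroxyphthalimide O=C1c2ccccc2C(=O)N1O
Why: Carbodiimide (Steglich-type) esterification gives the redox-active ester, with the trans arrangement retained because it is the stable epimer.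

Step 6
Reactants: 9 5,7-dihydroxy-4H-chromen-4-one
Product: 10 5-hydroxy-7-methoxy-4H-chromen-4-one
Conditions: MeI (1.1 equiv), K2CO3, acetone, 40 °C
Reagents that add atoms: iodomethane CI
Why: Williamson methylation is selective for the acidic 7-hydroxyl because the 5-hydroxyl is chelated to the carbonyl.

Step 7
Reactants: 10 5-hydroxy-7-methoxy-4H-chromen-4-one
Product: 11 5-(benzyloxy)-7-methoxy-4H-chromen-4-one
Conditions: BnBr, K2CO3, DMF, 60 °C
Reagents that add atoms: benzyl bromide BrCc1ccccc1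
Why: Williamson benzylation of the chelated phenol under forcing carbonate conditions is safe here because the chromone has no stereocentre and no enolisable position.

Step 8
Reactants: 11 5-(benzyloxy)-7-methoxy-4H-chromen-4-one; 12 4-methoxyphenylboronic acid
Product: 13 (2R)-5-(benzyloxy)-7-methoxy-2-(4-methoxyphenyl)chroman-4-one
Conditions: [Rh(OH)(cod)]2 (cat.), MeO-F12-BIPHEP (the ligand antipode that gives 2R), toluene/H2O 10:1, 30 °C
Reagents that add atoms: none
Why: Rhodium-catalysed asymmetric 1,4-addition of an arylboronic acid to a chromone (Hayashi–Miyaura reaction) sets C2 as R under ligand control, the aryl–rhodium species with the electron-poor atropisomeric bisphosphine inserting C2=C3 on one face before water protonates the enolate; the ligand hand is confirmed by chiral HPLC against 3, the mirror image of 13, and any minor enantiomer would end as a separable diastereomer after step 16.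

Step 9
Reactants: 13 (2R)-5-(benzyloxy)-7-methoxy-2-(4-methoxyphenyl)chroman-4-one
Product: 16 methyl (2R,3R)-4-(benzyloxy)-6-methoxy-2-(4-methoxyphenyl)-2,3-dihydrobenzofuran-3-carboxylate, via enol ether 14 (not isolated), via C3 iodane ketal 15 (not isolated)
Conditions: PhI(OAc)2 (1.2 equiv), H2SO4 (0.5 equiv), HC(OMe)3, 0 °C → rt; aq. NaHCO3 work-up
Reagents that add atoms: trimethyl orthoformate COC(OC)OC (ester methoxy group); water O (ester carbonyl oxygen, on hydrolytic work-up)
Why: The oxidative flavanone ring contraction of step 3 in the mirror-image series: anti iodination at C3, invertive 1,2-shift of the ring-A carbon and ester formation should give the trans (2R,3R) ester with C2 untouched.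

Step 10
Reactants: 16 methyl (2R,3R)-4-(benzyloxy)-6-methoxy-2-(4-methoxyphenyl)-2,3-dihydrobenzofuran-3-carboxylate
Product: 17 (2R,3R)-4-(benzyloxy)-6-methoxy-2-(4-methoxyphenyl)-2,3-dihydrobenzofuran-3-carboxylic acid
Conditions: LiOH·H2O, THF/MeOH/H2O, 40 °C; then 1 M HCl
Reagents that add atoms: lithium hydroxide [Li+].[OH-]
Why: Saponification as in step 4, with the trans acid as the stable epimer.

Step 11
Reactants: 17 (2R,3R)-4-(benzyloxy)-6-methoxy-2-(4-methoxyphenyl)-2,3-dihydrobenzofuran-3-carboxylic acid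
Product: 18 1,3-dioxoisoindolin-2-yl (2R,3R)-4-(benzyloxy)-6-methoxy-2-(4-methoxyphenyl)-2,3-dihydrobenzofuran-3-carboxylate
Conditions: N-hydroxyphthalimide, iPrN=C=NiPr, DMAP (cat.), CH2Cl2, rt
Reagents that add atoms: N-hydroxyphthalimide O=C1c2ccccc2C(=O)N1O
Why: Carbodiimide esterification to the redox-active ester, as in step 5.

Step 12
Reactants: 18 1,3-dioxoisoindolin-2-yl (2R,3R)-4-(benzyloxy)-6-methoxy-2-(4-methoxyphenyl)-2,3-dihydrobenzofuran-3-carboxylate; 19 3,5-dimethoxyphenylmagnesium chloride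
Product: 21 (2R,3R)-4-(benzyloxy)-3-(3,5-dimethoxyphenyl)-6-methoxy-2-(4-methoxyphenyl)-2,3-dihydrobenzofuran, via arylzinc chloride 20 (not isolated)
Conditions: 19 (3 equiv), ZnCl2, LiCl, THF, 0 °C → rt; then 18, NiCl2·glyme (20 mol%), 4,4'-di-tert-butyl-2,2'-bipyridine (40 mol%), THF/DMF, rt
Reagents that add atoms: none
Why: Nickel-catalysed decarboxylative Negishi arylation of a secondary redox-active ester: electron transfer releases CO2 and the planar benzylic C3 radical, which the arylnickel species captures on the face away from the C2 aryl group to give the trans diaryl compound; the ring stays closed because the C2–O bond is nearly orthogonal to the singly occupied orbital.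

Step 13
Reactants: 21 (2R,3R)-4-(benzyloxy)-3-(3,5-dimethoxyphenyl)-6-methoxy-2-(4-methoxyphenyl)-2,3-dihydrobenzofuran
Product: 22 (2R,3R)-3-(3,5-dimethoxyphenyl)-6-methoxy-2-(4-methoxyphenyl)-2,3-dihydrobenzofuran-4-ol
Conditions: H2 (1 atm), Pd/C (10% Pd on carbon), EtOAc, rt
Reagents that add atoms: none
Why: Hydrogenolysis of the O-benzyl ether is much faster than cleavage of the ring C2–O bond in a neutral solvent and is stopped at full conversion of the benzyl ether.

Step 14
Reactants: 22 (2R,3R)-3-(3,5-dimethoxyphenyl)-6-methoxy-2-(4-methoxyphenyl)-2,3-dihydrobenzofuran-4-ol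
Product: 23 (2R,3R)-3-(3,5-dimethoxyphenyl)-6-methoxy-2-(4-methoxyphenyl)-2,3-dihydrobenzofuran-4-yl trifluoromethanesulfonate
Conditions: Tf2O, pyridine, CH2Cl2, 0 °C
Reagents that add atoms: triflic anhydride O=S(=O)(OS(=O)(=O)C(F)(F)F)C(F)(F)F
Why: O-Sulfonylation of the only free phenol turns the C4 oxygen into a leaving group for palladium.

Step 15
Reactants: 23 (2R,3R)-3-(3,5-dimethoxyphenyl)-6-methoxy-2-(4-methoxyphenyl)-2,3-dihydrobenzofuran-4-yl trifluoromethanesulfonate
Product: 24 (2R,3R)-4-bromo-3-(3,5-dimethoxyphenyl)-6-methoxy-2-(4-methoxyphenyl)-2,3-dihydrobenzofuran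
Conditions: Pd2(dba)3 (2.5 mol%), t-BuBrettPhos (7.5 mol%), KBr (2 equiv), KF (0.5 equiv), 1,4-dioxane, 130 °C
Reagents that add atoms: potassium bromide [K+].[Br-]
Why: Palladium-catalysed triflate-to-bromide exchange (oxidative addition to zerovalent palladium, triflate/bromide metathesis, C–Br reductive elimination forced by the bulky biaryl phosphine) supplies the aryl bromide, the cleanest precursor of the arylzinc; C4 is meta to both ring oxygens, so direct halogenation could not reach it.

Step 16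
Reactants: 24 (2R,3R)-4-bromo-3-(3,5-dimethoxyphenyl)-6-methoxy-2-(4-methoxyphenyl)-2,3-dihydrobenzofuran; 8 1,3-dioxoisoindolin-2-yl (2S,3S)-4-(benzyloxy)-6-methoxy-2-(4-methoxyphenyl)-2,3-dihydrobenzofuran-3-carboxylate
Product: 27 (2S,3S)-4-(benzyloxy)-3-[(2R,3R)-3-(3,5-dimethoxyphenyl)-6-methoxy-2-(4-methoxyphenyl)-2,3-dihydrobenzofuran-4-yl]-6-methoxy-2-(4-methoxyphenyl)-2,3-dihydrobenzofuran, via aryllithium 25 (not isolated), via arylzinc chloride 26 (not isolated)
Conditions: 24 (1.6 equiv), t-BuLi (3.2 equiv), THF, −78 °C; ZnCl2 (THF), −78 °C → rt; then 8 (1 equiv), NiCl2·glyme (20 mol%), 4,4'-di-tert-butyl-2,2'-bipyridine (40 mol%), THF/DMF, rt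
Reagents that add atoms: none
Why: Bromine–lithium exchange and zincation at low temperature give the C4' arylzinc, and nickel-catalysed decarboxylative Negishi arylation of redox-active ester 8 then joins it to the planar C3 radical of unit 1 on the face away from the C2 aryl group, setting C3 of unit 1 trans (S) while C2 and both centres of unit 2 are spectators.

Step 17
Reactants: 27 (the coupled benzyl ether)
Product: 28 (2S,3S)-3-[(2R,3R)-3-(3,5-dimethoxyphenyl)-6-methoxy-2-(4-methoxyphenyl)-2,3-dihydrobenzofuran-4-yl]-6-methoxy-2-(4-methoxyphenyl)-2,3-dihydrobenzofuran-4-ol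
Conditions: H2 (1 atm), Pd/C (10% Pd on carbon), EtOAc, rt
Reagents that add atoms: none
Why: Hydrogenolysis of the single O-benzyl ether frees the C4 hydroxyl of unit 1 while the methyl ethers and both dihydrofuran rings remain.

Step 18
Reactants: 28 (the C4 phenol)
Product: 29 (2S,3S)-3-[(2R,3R)-3-(3,5-dimethoxyphenyl)-6-methoxy-2-(4-methoxyphenyl)-2,3-dihydrobenzofuran-4-yl]-6-methoxy-2-(4-methoxyphenyl)-2,3-dihydrobenzofuran-4-yl trifluoromethanesulfonate
Conditions: Tf2O, pyridine, CH2Cl2, 0 °C
Reagents that add atoms: triflic anhydride O=S(=O)(OS(=O)(=O)C(F)(F)F)C(F)(F)F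
Why: O-Sulfonylation of the only free phenol installs the coupling handle at C4 of unit 1.

Step 19
Reactants: 29 (the hexamethyl ether triflate)
Product: 30 (2S,3S)-3-[(2R,3R)-3-(3,5-dihydroxyphenyl)-6-hydroxy-2-(4-hydroxyphenyl)-2,3-dihydrobenzofuran-4-yl]-6-hydroxy-2-(4-hydroxyphenyl)-2,3-dihydrobenzofuran-4-yl trifluoromethanesulfonate
Conditions: BBr3 (excess), CH2Cl2, −78 → 0 °C; MeOH then water
Reagents that add atoms: none
Why: Lewis-acid cleavage of the six aryl methyl ethers is done while no alkene is present, so acid-triggered Friedel–Crafts closure of a stilbene cannot occur; the aryl triflate is inert to BBr3, and a C2–O bond that ionises should reclose to the trans ring because C3 is fixed.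

Step 20
Reactants: 30 (the hexaphenol triflate)
Product: 31 the hexakis(tert-butyldimethylsilyl) ether of 30
Conditions: TBSCl (9 equiv), imidazole, DMF, rt
Reagents that add atoms: tert-butyldimethylsilyl chloride CC(C)(C)[Si](C)(C)Cl
Why: Silylation of all six phenols gives a soluble, chromatographable coupling partner whose protecting groups come off with fluoride, compatible with a Z-stilbene.

Step 21
Reactants: 32 tert-butyl(4-ethynylphenoxy)dimethylsilane
Product: 33 (Z)-tert-butyldimethyl{4-[2-(4,4,5,5-tetramethyl-1,3,2-dioxaborolan-2-yl)vinyl]phenoxy}silane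
Conditions: [Rh(cod)Cl]2 (1.5 mol%), P(iPr)3 (6 mol%), Et3N, pinacolborane, cyclohexane, rt
Reagents that add atoms: pinacolborane CC1(C)OBOC1(C)C
Why: Rhodium-catalysed trans-hydroboration of a terminal alkyne through a vinylidene complex (Miyaura) places boron and the aryl group cis, giving the Z-alkenylboronate.

Step 22
Reactants: 31 the hexakis(silyl ether) triflate; 33 the Z-styrylboronate
Product: 34 heptakis-O-(tert-butyldimethylsilyl)-cis-miyabenol C
Conditions: Pd(OAc)2 (10 mol%), SPhos (20 mol%), K3PO4, THF/H2O 10:1, 50 °C, dark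
Reagents that add atoms: none
Why: Suzuki–Miyaura coupling of the aryl triflate with the alkenylboronate proceeds with retention of alkene geometry, and any silyl ether lost to the base does no harm because the next step removes them all.

Step 23
Reactants: 34 heptakis-O-(tert-butyldimethylsilyl)-cis-miyabenol C
Product: 35 cis-miyabenol C
Conditions: Bu4NF (8 equiv), AcOH (8 equiv), THF, 0 °C → rt, argon, dark
Reagents that add atoms: none
Why: Fluoride desilylation buffered with acetic acid frees the seven phenols without strong acid or base, so the Z alkene should neither isomerise nor cyclise and the 2-(4-hydroxyphenyl) rings should not open through quinone methides.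

**Compound list**

1 | (2S)-naringenin | O=C1C[C@@H](c2ccc(O)cc2)Oc2cc(O)cc(O)c12 | starting material
2 | (2S)-5-hydroxy-7-methoxy-2-(4-methoxyphenyl)chroman-4-one | O=C1C[C@@H](c2ccc(OC)cc2)Oc2cc(OC)cc(O)c12 | intermediate
3 | (2S)-5-(benzyloxy)-7-methoxy-2-(4-methoxyphenyl)chroman-4-one | O=C1C[C@@H](c2ccc(OC)cc2)Oc2cc(OC)cc(OCc3ccccc3)c12 | intermediate
4 | (2S)-5-(benzyloxy)-4,7-dimethoxy-2-(4-methoxyphenyl)-2H-chromene | COC1=C[C@@H](c2ccc(OC)cc2)Oc2cc(OC)cc(OCc3ccccc3)c12 | intermediate
5 | (2R,3R)-3-[acetoxy(phenyl)-λ3-iodanyl]-5-(benzyloxy)-4,4,7-trimethoxy-2-(4-methoxyphenyl)chromane (iodine trans to the aryl group; C2 descriptor changed by priority only) | COC1(OC)[C@H](I(OC(C)=O)c2ccccc2)[C@@H](c2ccc(OC)cc2)Oc2cc(OC)cc(OCc3ccccc3)c12 | intermediate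
6 | methyl (2S,3S)-4-(benzyloxy)-6-methoxy-2-(4-methoxyphenyl)-2,3-dihydrobenzofuran-3-carboxylate | c1ccccc1COc1cc(OC)cc2c1[C@H](C(=O)OC)[C@@H](c1ccc(OC)cc1)O2 | intermediate
7 | (2S,3S)-4-(benzyloxy)-6-methoxy-2-(4-methoxyphenyl)-2,3-dihydrobenzofuran-3-carboxylic acid | c1ccccc1COc1cc(OC)cc2c1[C@H](C(=O)O)[C@@H](c1ccc(OC)cc1)O2 | intermediate
8 | 1,3-dioxoisoindolin-2-yl (2S,3S)-4-(benzyloxy)-6-methoxy-2-(4-methoxyphenyl)-2,3-dihydrobenzofuran-3-carboxylate | c1ccccc1COc1cc(OC)cc2c1[C@H](C(=O)ON1C(=O)c3ccccc3C1=O)[C@@H](c1ccc(OC)cc1)O2 | intermediate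
9 | 5,7-dihydroxy-4H-chromen-4-one | O=c1ccoc2cc(O)cc(O)c12 | starting material
10 | 5-hydroxy-7-methoxy-4H-chromen-4-one | O=c1ccoc2cc(OC)cc(O)c12 | intermediate
11 | 5-(benzyloxy)-7-methoxy-4H-chromen-4-one | O=c1ccoc2cc(OC)cc(OCc3ccccc3)c12 | intermediate
12 | 4-methoxyphenylboronic acid | COc1ccc(B(O)O)cc1 | starting material
13 | (2R)-5-(benzyloxy)-7-methoxy-2-(4-methoxyphenyl)chroman-4-one | O=C1C[C@H](c2ccc(OC)cc2)Oc2cc(OC)cc(OCc3ccccc3)c12 | intermediate
14 | (2R)-5-(benzyloxy)-4,7-dimethoxy-2-(4-methoxyphenyl)-2H-chromene | COC1=C[C@H](c2ccc(OC)cc2)Oc2cc(OC)cc(OCc3ccccc3)c12 | intermediate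
15 | (2S,3S)-3-[acetoxy(phenyl)-λ3-iodanyl]-5-(benzyloxy)-4,4,7-trimethoxy-2-(4-methoxyphenyl)chromane (iodine trans to the aryl group) | COC1(OC)[C@@H](I(OC(C)=O)c2ccccc2)[C@H](c2ccc(OC)cc2)Oc2cc(OC)cc(OCc3ccccc3)c12 | intermediate
16 | methyl (2R,3R)-4-(benzyloxy)-6-methoxy-2-(4-methoxyphenyl)-2,3-dihydrobenzofuran-3-carboxylate | c1ccccc1COc1cc(OC)cc2c1[C@@H](C(=O)OC)[C@H](c1ccc(OC)cc1)O2 | intermediate
17 | (2R,3R)-4-(benzyloxy)-6-methoxy-2-(4-methoxyphenyl)-2,3-dihydrobenzofuran-3-carboxylic acid | c1ccccc1COc1cc(OC)cc2c1[C@@H](C(=O)O)[C@H](c1ccc(OC)cc1)O2 | intermediate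
18 | 1,3-dioxoisoindolin-2-yl (2R,3R)-4-(benzyloxy)-6-methoxy-2-(4-methoxyphenyl)-2,3-dihydrobenzofuran-3-carboxylate | c1ccccc1COc1cc(OC)cc2c1[C@@H](C(=O)ON1C(=O)c3ccccc3C1=O)[C@H](c1ccc(OC)cc1)O2 | intermediate
19 | 3,5-dimethoxyphenylmagnesium chloride | COc1cc(OC)cc([Mg]Cl)c1 | starting material
20 | (3,5-dimethoxyphenyl)zinc chloride | COc1cc(OC)cc([Zn]Cl)c1 | intermediate
21 | (2R,3R)-4-(benzyloxy)-3-(3,5-dimethoxyphenyl)-6-methoxy-2-(4-methoxyphenyl)-2,3-dihydrobenzofuran | c1ccccc1COc1cc(OC)cc2c1[C@@H](c1cc(OC)cc(OC)c1)[C@H](c1ccc(OC)cc1)O2 | intermediate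
22 | (2R,3R)-3-(3,5-dimethoxyphenyl)-6-methoxy-2-(4-methoxyphenyl)-2,3-dihydrobenzofuran-4-ol | Oc1cc(OC)cc2c1[C@@H](c1cc(OC)cc(OC)c1)[C@H](c1ccc(OC)cc1)O2 | intermediate
23 | (2R,3R)-3-(3,5-dimethoxyphenyl)-6-methoxy-2-(4-methoxyphenyl)-2,3-dihydrobenzofuran-4-yl trifluoromethanesulfonate | O=S(=O)(Oc1cc(OC)cc2c1[C@@H](c1cc(OC)cc(OC)c1)[C@H](c1ccc(OC)cc1)O2)C(F)(F)F | intermediate
24 | (2R,3R)-4-bromo-3-(3,5-dimethoxyphenyl)-6-methoxy-2-(4-methoxyphenyl)-2,3-dihydrobenzofuran | Brc1cc(OC)cc2c1[C@@H](c1cc(OC)cc(OC)c1)[C@H](c1ccc(OC)cc1)O2 | intermediate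
25 | [(2R,3R)-3-(3,5-dimethoxyphenyl)-6-methoxy-2-(4-methoxyphenyl)-2,3-dihydrobenzofuran-4-yl]lithium | [Li]c1cc(OC)cc2c1[C@@H](c1cc(OC)cc(OC)c1)[C@H](c1ccc(OC)cc1)O2 | intermediate
26 | [(2R,3R)-3-(3,5-dimethoxyphenyl)-6-methoxy-2-(4-methoxyphenyl)-2,3-dihydrobenzofuran-4-yl]zinc chloride | Cl[Zn]c1cc(OC)cc2c1[C@@H](c1cc(OC)cc(OC)c1)[C@H](c1ccc(OC)cc1)O2 | intermediate
27 | (2S,3S)-4-(benzyloxy)-3-[(2R,3R)-3-(3,5-dimethoxyphenyl)-6-methoxy-2-(4-methoxyphenyl)-2,3-dihydrobenzofuran-4-yl]-6-methoxy-2-(4-methoxyphenyl)-2,3-dihydrobenzofuran | c1ccccc1COc1cc(OC)cc2c1[C@H](c1cc(OC)cc3c1[C@@H](c1cc(OC)cc(OC)c1)[C@H](c1ccc(OC)cc1)O3)[C@@H](c1ccc(OC)cc1)O2 | intermediate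
28 | (2S,3S)-3-[(2R,3R)-3-(3,5-dimethoxyphenyl)-6-methoxy-2-(4-methoxyphenyl)-2,3-dihydrobenzofuran-4-yl]-6-methoxy-2-(4-methoxyphenyl)-2,3-dihydrobenzofuran-4-ol | Oc1cc(OC)cc2c1[C@H](c1cc(OC)cc3c1[C@@H](c1cc(OC)cc(OC)c1)[C@H](c1ccc(OC)cc1)O3)[C@@H](c1ccc(OC)cc1)O2 | intermediate
29 | (2S,3S)-3-[(2R,3R)-3-(3,5-dimethoxyphenyl)-6-methoxy-2-(4-methoxyphenyl)-2,3-dihydrobenzofuran-4-yl]-6-methoxy-2-(4-methoxyphenyl)-2,3-dihydrobenzofuran-4-yl trifluoromethanesulfonate | O=S(=O)(Oc1cc(OC)cc2c1[C@H](c1cc(OC)cc3c1[C@@H](c1cc(OC)cc(OC)c1)[C@H](c1ccc(OC)cc1)O3)[C@@H](c1ccc(OC)cc1)O2)C(F)(F)F | intermediate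
30 | (2S,3S)-3-[(2R,3R)-3-(3,5-dihydroxyphenyl)-6-hydroxy-2-(4-hydroxyphenyl)-2,3-dihydrobenzofuran-4-yl]-6-hydroxy-2-(4-hydroxyphenyl)-2,3-dihydrobenzofuran-4-yl trifluoromethanesulfonate | O=S(=O)(Oc1cc(O)cc2c1[C@H](c1cc(O)cc3c1[C@@H](c1cc(O)cc(O)c1)[C@H](c1ccc(O)cc1)O3)[C@@H](c1ccc(O)cc1)O2)C(F)(F)F | intermediate
31 | hexakis(tert-butyldimethylsilyl) ether of 30 (C4 triflate of unit 1 retained) | O=S(=O)(Oc1cc(O[Si](C)(C)C(C)(C)C)cc2c1[C@H](c1cc(O[Si](C)(C)C(C)(C)C)cc3c1[C@@H](c1cc(O[Si](C)(C)C(C)(C)C)cc(O[Si](C)(C)C(C)(C)C)c1)[C@H](c1ccc(O[Si](C)(C)C(C)(C)C)cc1)O3)[C@@H](c1ccc(O[Si](C)(C)C(C)(C)C)cc1)O2)C(F)(F)F | intermediate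
32 | tert-butyl(4-ethynylphenoxy)dimethylsilane | C#Cc1ccc(O[Si](C)(C)C(C)(C)C)cc1 | starting material
33 | (Z)-tert-butyldimethyl{4-[2-(4,4,5,5-tetramethyl-1,3,2-dioxaborolan-2-yl)vinyl]phenoxy}silane | CC(C)(C)[Si](C)(C)Oc1ccc(/C=C\B2OC(C)(C)C(C)(C)O2)cc1 | intermediate
34 | heptakis-O-(tert-butyldimethylsilyl)-cis-miyabenol C | CC(C)(C)[Si](C)(C)Oc1ccc(/C=C\c2cc(O[Si](C)(C)C(C)(C)C)cc3c2[C@H](c2cc(O[Si](C)(C)C(C)(C)C)cc4c2[C@@H](c2cc(O[Si](C)(C)C(C)(C)C)cc(O[Si](C)(C)C(C)(C)C)c2)[C@H](c2ccc(O[Si](C)(C)C(C)(C)C)cc2)O4)[C@@H](c2ccc(O[Si](C)(C)C(C)(C)C)cc2)O3)cc1 | intermediate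
35 | cis-miyabenol C | Oc1ccc(/C=C\c2cc(O)cc3c2[C@H](c2cc(O)cc4c2[C@@H](c2cc(O)cc(O)c2)[C@H](c2ccc(O)cc2)O4)[C@@H](c2ccc(O)cc2)O3)cc1 | target

**Step count**

Total: 23 steps. Longest linear sequence: 17 steps (steps 6–20, 22 and 23, from 5,7-dihydroxychromone 9).

**Steps most likely to fail**

Step 16. Transmetalation of the ortho-branched arylzinc to nickel and capture of the crowded C3 radical may both be slow, so the radical would be lost to hydrogen abstraction or dimerisation and the arylzinc to protonation. Proton transfer from the diarylmethine C3'–H to the aryllithium before zincation would open the ring of unit 2. The fallback sets out from acid 7 and bromide 24 and comes back to the route at 27. It is a metallaphotoredox decarboxylative arylation (Ir[dF(CF3)ppy]2(dtbbpy)PF6, NiCl2·glyme, 4,4'-di-tert-butyl-2,2'-bipyridine, Cs2CO3, DMF, blue light, rt). The carboxylate of 7 is oxidised by the excited photocatalyst to the same C3 radical, and the aryl bromide enters nickel by oxidative addition, so no aryllithium, arylzinc or redox-active ester is needed. No new compound is made on the way (F0).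

Step 3. The 4-methoxyphenyl group may shift from C2 to C3 in place of the ring-A carbon (isoflavone), the iodane may eliminate to the flavone, the iodine reagent may attack the electron-rich ring A, and acid may ionise the C2–O bond and erode the configuration. The fallback sets out from 3 and comes back at 6, reaching the same skeletal change through a carbene. Detrifluoroacetylative diazo transfer starts with LiN(SiMe3)2 in THF at −78 °C and CF3CO2CH2CF3, which give the α-trifluoroacetyl ketone F1. MsN3, Et3N and water in MeCN then give the 3-diazo ketone F2. Irradiation (365 nm) in MeOH triggers the Wolff rearrangement, in which the ring-A carbon migrates from the carbonyl carbon to C3 to give the ketene F3, which methanol traps. Brief treatment with DBU converts any cis ester F4 into the trans ester 6.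

Step 22. Oxidative addition at the C4 triflate, which sits next to the bulky C3 substituent, may be slow; the alkenylboronate may protodeboronate; and the Z alkene may isomerise on palladium. The fallback sets out from triflate 31 and alkyne 32 and comes back at 34. Sonogashira coupling (PdCl2(PPh3)2, CuI, Et3N, DMF, 70 °C) gives the diaryl alkyne F5. Semi-hydrogenation over Pd/CaCO3 poisoned with Pb(OAc)2 (Lindlar) with quinoline and H2 in EtOAc then delivers the Z alkene 34 by syn addition of hydrogen. Step 21 is not needed in this variant.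

**Further compounds**

F0 | step 16 | none | none
F1 | step 3 | (2S)-5-(benzyloxy)-7-methoxy-2-(4-methoxyphenyl)-3-(trifluoroacetyl)chroman-4-one (C3 epimers and enol form) | O=C1C(C(=O)C(F)(F)F)[C@@H](c2ccc(OC)cc2)Oc2cc(OC)cc(OCc3ccccc3)c12
F2 | step 3 | (2R)-5-(benzyloxy)-3-diazo-7-methoxy-2-(4-methoxyphenyl)chroman-4-one (C2 arrangement as in 3; descriptor changed by priority only) | O=C1C(=[N+]=[N-])[C@@H](c2ccc(OC)cc2)Oc2cc(OC)cc(OCc3ccccc3)c12
F3 | step 3 | (2R)-4-(benzyloxy)-6-methoxy-2-(4-methoxyphenyl)-3-(oxomethylidene)-2,3-dihydrobenzofuran (ketene; C2 arrangement as in 3) | c1ccccc1COc1cc(OC)cc2c1C(=C=O)[C@@H](c1ccc(OC)cc1)O2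
F4 | step 3 | methyl (2S,3R)-4-(benzyloxy)-6-methoxy-2-(4-methoxyphenyl)-2,3-dihydrobenzofuran-3-carboxylate (cis ester) | c1ccccc1COc1cc(OC)cc2c1[C@@H](C(=O)OC)[C@@H](c1ccc(OC)cc1)O2
F5 | step 22 | heptakis-O-(tert-butyldimethylsilyl) diaryl alkyne (C≡C in place of the Z alkene of 34) | CC(C)(C)[Si](C)(C)Oc1ccc(C#Cc2cc(O[Si](C)(C)C(C)(C)C)cc3c2[C@H](c2cc(O[Si](C)(C)C(C)(C)C)cc4c2[C@@H](c2cc(O[Si](C)(C)C(C)(C)C)cc(O[Si](C)(C)C(C)(C)C)c2)[C@H](c2ccc(O[Si](C)(C)C(C)(C)C)cc2)O4)[C@@H](c2ccc(O[Si](C)(C)C(C)(C)C)cc2)O3)cc1
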